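**Plan**
- Retrosynthesis: cut the C3–O acyl bond (angelate); trace the (13Z)-15,16-diol back to a 3-furyl ring and the C2 hydroxyl back to a C3 ketone enolate; then open ring B (C9–C10) and ring A (C4–C5) together with the C8=C17 alkene to an acyclic (E,E)-epoxy diene; cut that chain at C11–C12 into farnesyl bromide and a furylmethyl Grignard reagent.
- Forward: C11–C12 coupling, terminal allylic oxidation, asymmetric epoxidation; one titanocene-mediated radical cascade closes ring A, then ring B, and leaves the exocyclic alkene; then C3 ketone, C2 hydroxylation, reduction, angelate, furan-to-enediol unmasking, desilylation.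
- Enabling feature: the C3 carbinol next to quaternary C4 (an epoxide retron), the ring bonds C4–C5 and C9–C10 lying 1,5 along the chain C4/C5=C10/C9=C8, two six-membered trans-fused rings (chair–chair cascade), and the C8=C17 methylene, where the last (C8) radical sheds a hydrogen.
- Stereochemistry: C3 from Sharpless epoxidation with D-(−)-diethyl tartrate; C4, C5, C10 and C9 relayed from it in the cascade; C2 by enolate hydroxylation anti to the axial C4 and C10 methyl groups; C3 re-set by axial hydride delivery; 13Z from the furan ring; ester Z from angelic acid.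

Key step: step 6

Remark: labdane numbering is used for the bicyclic compounds (ring A = C1–C5, C10; ring B = C5–C10; C17 = exocyclic methylene carbon; C18 = the C4 substituent trans to the C10 methyl group C20). The target is taken as the (2S,3S,4S,5S,9R,10S,13Z) ent-labdane defined by the given SMILES.

**Step 1**
Reactants: 1 furan-3-ylmethanol
Product: 2 3-(chloromethyl)furan
Conditions: SOCl2, pyridine, Et2O, 0 °C
Reagents that add atoms: thionyl chloride, O=S(Cl)Cl
Why: Chlorodehydroxylation of the primary furylmethyl alcohol through its chlorosulfite, with pyridine taking up HCl so that the acid-sensitive furan survives, should give the halide needed for the Grignard reagent, and no stereocentre is involved.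

**Step 2**
Reactants: 2 3-(chloromethyl)furan; 3 (2E,6E)-farnesyl bromide
Product: 5 3-[(3E,7E)-4,8,12-trimethyltrideca-3,7,11-trien-1-yl]furan, via Grignard reagent 4 (not isolated)
Conditions: Mg, THF, 0 °C to rt; then 3, Li2CuCl4 (cat.), THF, −78 to 0 °C
Reagents that add atoms: none
Why: Copper-catalysed Grignard cross-coupling of the furylmethyl Grignard reagent with the primary allylic bromide should proceed by direct (SN2, head-to-head) substitution with retention of the 2E geometry, the classical assembly of 3-alkylfuran terpenes, and no stereocentre is formed.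

**Step 3**
Reactants: 5 3-[(3E,7E)-4,8,12-trimethyltrideca-3,7,11-trien-1-yl]furan
Product: 6 (2E,6E,10E)-13-(furan-3-yl)-2,6,10-trimethyltrideca-2,6,10-trien-1-ol
Conditions: SeO2 (cat.), t-BuOOH, salicylic acid (cat.), CH2Cl2, 0 °C to rt, partial conversion with recovery of 5
Reagents that add atoms: tert-butyl hydroperoxide, CC(C)(C)OO
Why: Selenium dioxide allylic oxidation (ene reaction, then [2,3]-sigmatropic shift of the allylseleninic acid) should attack the terminal isopropylidene group, the least hindered trisubstituted alkene, at its E-methyl group and give the (E)-allylic alcohol, under conditions that furanoterpenes of this kind are known to tolerate.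

**Step 4**
Reactants: 6 (2E,6E,10E)-13-(furan-3-yl)-2,6,10-trimethyltrideca-2,6,10-trien-1-ol
Product: 7 [(2R,3R)-3-[(3E,7E)-10-(furan-3-yl)-3,7-dimethyldeca-3,7-dien-1-yl]-2-methyloxiran-2-yl]methanol
Conditions: Ti(OiPr)4 (cat.), D-(−)-diethyl tartrate (cat.), t-BuOOH, 4 Å MS, CH2Cl2, −20 °C
Reagents that add atoms: tert-butyl hydroperoxide, CC(C)(C)OO
Why: Sharpless asymmetric epoxidation is directed by the allylic hydroxyl, so only the terminal alkene reacts, and with D-(−)-diethyl tartrate it should give the (2R,3R)-epoxy alcohol (the mirror-image series of that formed from (E)-allylic alcohols with the L-(+)-ester), which fixes the carbon that becomes C3.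

**Step 5**
Reactants: 7 [(2R,3R)-3-[(3E,7E)-10-(furan-3-yl)-3,7-dimethyldeca-3,7-dien-1-yl]-2-methyloxiran-2-yl]methanol
Product: 8 tert-butyl{[(2R,3R)-3-[(3E,7E)-10-(furan-3-yl)-3,7-dimethyldeca-3,7-dien-1-yl]-2-methyloxiran-2-yl]methoxy}dimethylsilane
Conditions: TBSCl, imidazole, DMF, 0 °C to rt
Reagents that add atoms: tert-butyldimethylsilyl chloride, CC(C)(C)[Si](C)(C)Cl
Why: Imidazole-promoted silylation of the primary alcohol masks it for the later oxidation at C3 and makes the future C4 substituent bulky, which serves the key step, while the epoxide is left untouched.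

**Step 6**
Reactants: 8 tert-butyl{[(2R,3R)-3-[(3E,7E)-10-(furan-3-yl)-3,7-dimethyldeca-3,7-dien-1-yl]-2-methyloxiran-2-yl]methoxy}dimethylsilane
Product: 10 (3R,4S,5S,9R,10S)-18-(tert-butyldimethylsilyloxy)-15,16-epoxylabda-8(17),13(16),14-trien-3-ol, via trimethylsilyl ether 9 (not isolated)
Conditions: Cp2TiCl2 (cat.), Mn dust, Me3SiCl, 2,4,6-collidine, dry THF, rt; then K2CO3, MeOH, 0 °C
Reagents that add atoms: none
Why: Cp2TiCl (trivalent titanium, formed in the flask from Cp2TiCl2 and Mn) opens the epoxide by single-electron transfer at the more substituted carbon to give the tertiary C4 radical with a C3–O–Ti bond; this radical adds to C5 (closing ring A), the tertiary C10 radical so formed adds to C9 of the C8=C9 alkene and thereby makes the C9–C10 bond that closes ring B, and the final tertiary C8 radical is captured by a second Cp2TiCl and loses a hydrogen from the C17 methyl group to leave the exocyclic alkene, while Me3SiCl with collidine takes the titanium off oxygen and hydride and Mn returns it to the trivalent state. The closest known reaction type is the titanocene-catalysed radical cascade cyclization of epoxypolyprenes to 3-hydroxy-8(17)-ene drimanes and labdanes, including epoxides that carry a protected hydroxymethyl group at the tertiary carbon. Ring A and ring B each close by a 6-endo-trig radical addition, through a chair–chair arrangement of the (E,E)-diene chain. C3 is carried over unchanged from the Sharpless epoxide and its titanium alkoxide sits equatorial; at the planar C4 radical the bulky silyloxymethyl group takes the equatorial site, away from the developing axial C10 methyl group; the trans ring fusion at C5 and C10 follows from the chair transition state of the E-alkene; and at C9 the furylethyl chain ends equatorial, cis to the C10 methyl group. The step needs termination to the 8(17)-alkene in preference to endocyclic isomers, to simple reduction or to a third closure onto the furan: capture of the hindered tertiary radical by Cp2TiCl followed by beta-hydride loss from the least hindered methyl group, in dry medium, should secure the first two, and the polarity mismatch between the nucleophilic tertiary radical and the electron-rich furan the last.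

**Step 7**
Reactants: 10 (3R,4S,5S,9R,10S)-18-(tert-butyldimethylsilyloxy)-15,16-epoxylabda-8(17),13(16),14-trien-3-ol
Product: 11 (4S,5S,9R,10S)-18-(tert-butyldimethylsilyloxy)-15,16-epoxylabda-8(17),13(16),14-trien-3-one
Conditions: Dess–Martin periodinane, CH2Cl2, rt
Reagents that add atoms: none
Why: Dess–Martin oxidation of the secondary C3 alcohol to the ketone runs under near-neutral conditions that leave the furan, the exocyclic alkene and the silyl ether alone, and the neighbouring C4 is quaternary and cannot epimerise.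

**Step 8**
Reactants: 11 (4S,5S,9R,10S)-18-(tert-butyldimethylsilyloxy)-15,16-epoxylabda-8(17),13(16),14-trien-3-one
Product: 13 (2S,4S,5S,9R,10S)-18-(tert-butyldimethylsilyloxy)-2-hydroxy-15,16-epoxylabda-8(17),13(16),14-trien-3-one, via potassium enolate 12 (not isolated)
Conditions: KHMDS, THF, −78 °C; then trans-3-phenyl-2-(phenylsulfonyl)oxaziridine, −78 °C; aq. NH4Cl
Reagents that add atoms: trans-3-phenyl-2-(phenylsulfonyl)oxaziridine (Davis oxaziridine), O=S(=O)(N1OC1c1ccccc1)c1ccccc1
Why: The ketone can enolise only toward C2 because C4 is quaternary, and Davis oxaziridine hydroxylation of the potassium enolate should occur on the face away from the two axial methyl groups at C4 and C10, which puts the new hydroxyl equatorial (2S), while this electrophilic oxygen donor leaves the alkene and the furan alone.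

**Step 9**
Reactants: 13 (2S,4S,5S,9R,10S)-18-(tert-butyldimethylsilyloxy)-2-hydroxy-15,16-epoxylabda-8(17),13(16),14-trien-3-one
Product: 14 (2S,4S,5S,9R,10S)-18-(tert-butyldimethylsilyloxy)-2-(triethylsilyloxy)-15,16-epoxylabda-8(17),13(16),14-trien-3-one
Conditions: Et3SiOTf, 2,6-lutidine, CH2Cl2, −78 °C
Reagents that add atoms: triethylsilyl trifluoromethanesulfonate, CC[Si](CC)(CC)OS(=O)(=O)C(F)(F)F
Why: Silylation with the silyl triflate and a hindered pyridine base at low temperature caps the ketol hydroxyl before ketol transposition can set in and differentiates O2 from O3 for the later esterification.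

**Step 10**
Reactants: 14 (2S,4S,5S,9R,10S)-18-(tert-butyldimethylsilyloxy)-2-(triethylsilyloxy)-15,16-epoxylabda-8(17),13(16),14-trien-3-one
Product: 15 (2S,3S,4S,5S,9R,10S)-18-(tert-butyldimethylsilyloxy)-2-(triethylsilyloxy)-15,16-epoxylabda-8(17),13(16),14-trien-3-ol
Conditions: NaBH4, CeCl3·7H2O, MeOH–THF, −40 °C
Reagents that add atoms: none
Why: Luche reduction should deliver hydride along the axial trajectory on the face away from the axial C4 methyl group, giving the equatorial C3 alcohol trans to the C2 silyloxy group (3S), and the weakly acidic cerium medium suppresses 1,2-silyl migration.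

**Step 11**
Reactants: 15 (2S,3S,4S,5S,9R,10S)-18-(tert-butyldimethylsilyloxy)-2-(triethylsilyloxy)-15,16-epoxylabda-8(17),13(16),14-trien-3-ol; 16 angelic acid
Product: 18 (2S,3S,4S,5S,9R,10S)-18-(tert-butyldimethylsilyloxy)-2-(triethylsilyloxy)-15,16-epoxylabda-8(17),13(16),14-trien-3-yl (2Z)-2-methylbut-2-enoate, via mixed anhydride 17 (not isolated)
Conditions: 16, 2,4,6-trichlorobenzoyl chloride, Et3N, toluene, rt; then 15, DMAP, toluene, 70 °C
Reagents that add atoms: none
Why: Yamaguchi esterification through the mixed anhydride, attacked under DMAP catalysis at its unhindered angeloyl carbonyl, is a standard way to place an angelate on a hindered secondary alcohol and should keep the Z geometry because no strong base is present.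

**Step 12**
Reactants: 18 (2S,3S,4S,5S,9R,10S)-18-(tert-butyldimethylsilyloxy)-2-(triethylsilyloxy)-15,16-epoxylabda-8(17),13(16),14-trien-3-yl (2Z)-2-methylbut-2-enoate
Product: 21 (2S,3S,4S,5S,9R,10S,13Z)-18-(tert-butyldimethylsilyloxy)-15,16-dihydroxy-2-(triethylsilyloxy)labda-8(17),13-dien-3-yl (2Z)-2-methylbut-2-enoate, via furan endoperoxide 19 (not isolated), via cis-enedial 20 (not isolated)
Conditions: O2, visible light, tetraphenylporphyrin (cat.), CH2Cl2, −78 °C; Me2S, −78 to −20 °C; then NaBH4, CeCl3·7H2O, MeOH, −78 to 0 °C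
Reagents that add atoms: oxygen (as singlet oxygen), O=O
Why: [4+2] cycloaddition of singlet oxygen to the furan gives the endoperoxide, dimethyl sulfide reduces it to the cis-enedial and Luche reduction of both aldehydes gives the diol, so that the 13Z geometry is inherited from the furan ring, while singlet oxygen reacts far faster with the furan than with the 1,1-disubstituted alkene or the electron-poor angelate and NaBH4 with CeCl3 at low temperature leaves the conjugated ester alone.

**Step 13**
Reactants: 21 (2S,3S,4S,5S,9R,10S,13Z)-18-(tert-butyldimethylsilyloxy)-15,16-dihydroxy-2-(triethylsilyloxy)labda-8(17),13-dien-3-yl (2Z)-2-methylbut-2-enoate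
Product: 22 (2S,3S,4S,5S,9R,10S,13Z)-2,15,16,18-tetrahydroxylabda-8(17),13-dien-3-yl (2Z)-2-methylbut-2-enoate
Conditions: HF·pyridine, pyridine, THF, 0 °C to rt
Reagents that add atoms: none
Why: Fluoride-induced cleavage of the triethylsilyl and tert-butyldimethylsilyl ethers under pyridine-buffered, mildly acidic conditions should free the hydroxyl groups without acyl migration or isomerisation of the angelate.

**Compound list**

1 | furan-3-ylmethanol | OCc1ccoc1 | starting material
2 | 3-(chloromethyl)furan | ClCc1ccoc1 | intermediate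
3 | (2E,6E)-farnesyl bromide, (2E,6E)-1-bromo-3,7,11-trimethyldodeca-2,6,10-triene | BrC/C=C(\C)CC/C=C(\C)CCC=C(C)C | starting material
4 | (furan-3-ylmethyl)magnesium chloride | Cl[Mg]Cc1ccoc1 | intermediate (not isolated)
5 | 3-[(3E,7E)-4,8,12-trimethyltrideca-3,7,11-trien-1-yl]furan | o1ccc(c1)CC/C=C(\C)CC/C=C(\C)CCC=C(C)C | intermediate
6 | (2E,6E,10E)-13-(furan-3-yl)-2,6,10-trimethyltrideca-2,6,10-trien-1-ol | o1ccc(c1)CC/C=C(\C)CC/C=C(\C)CC/C=C(\C)CO | intermediate
7 | [(2R,3R)-3-[(3E,7E)-10-(furan-3-yl)-3,7-dimethyldeca-3,7-dien-1-yl]-2-methyloxiran-2-yl]methanol | o1ccc(c1)CC/C=C(\C)CC/C=C(\C)CC[C@H]1O[C@]1(C)CO | intermediate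
8 | tert-butyl{[(2R,3R)-3-[(3E,7E)-10-(furan-3-yl)-3,7-dimethyldeca-3,7-dien-1-yl]-2-methyloxiran-2-yl]methoxy}dimethylsilane | o1ccc(c1)CC/C=C(\C)CC/C=C(\C)CC[C@H]1O[C@]1(C)CO[Si](C)(C)C(C)(C)C | intermediate
9 | (3R,4S,5S,9R,10S)-18-(tert-butyldimethylsilyloxy)-3-(trimethylsilyloxy)-15,16-epoxylabda-8(17),13(16),14-triene | C=C1CC[C@H]2[C@@](C)(CC[C@@H](O[Si](C)(C)C)[C@]2(C)CO[Si](C)(C)C(C)(C)C)[C@@H]1CCc1ccoc1 | intermediate (not isolated)
10 | (3R,4S,5S,9R,10S)-18-(tert-butyldimethylsilyloxy)-15,16-epoxylabda-8(17),13(16),14-trien-3-ol (trans-decalin; 3-OH and CH2OTBS equatorial; C4 methyl axial, cis to the C10 methyl; furylethyl chain at C9 equatorial) | C=C1CC[C@H]2[C@@](C)(CC[C@@H](O)[C@]2(C)CO[Si](C)(C)C(C)(C)C)[C@@H]1CCc1ccoc1 | intermediate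
11 | (4S,5S,9R,10S)-18-(tert-butyldimethylsilyloxy)-15,16-epoxylabda-8(17),13(16),14-trien-3-one | C=C1CC[C@H]2[C@@](C)(CCC(=O)[C@]2(C)CO[Si](C)(C)C(C)(C)C)[C@@H]1CCc1ccoc1 | intermediate
12 | potassium (4S,5S,9R,10S)-18-(tert-butyldimethylsilyloxy)-15,16-epoxylabda-2,8(17),13(16),14-tetraen-3-olate | C=C1CC[C@H]2[C@@](C)(CC=C([O-])[C@]2(C)CO[Si](C)(C)C(C)(C)C)[C@@H]1CCc1ccoc1.[K+] | intermediate (not isolated)
13 | (2S,4S,5S,9R,10S)-18-(tert-butyldimethylsilyloxy)-2-hydroxy-15,16-epoxylabda-8(17),13(16),14-trien-3-one (2-OH equatorial) | C=C1CC[C@H]2[C@@](C)(C[C@H](O)C(=O)[C@]2(C)CO[Si](C)(C)C(C)(C)C)[C@@H]1CCc1ccoc1 | intermediate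
14 | (2S,4S,5S,9R,10S)-18-(tert-butyldimethylsilyloxy)-2-(triethylsilyloxy)-15,16-epoxylabda-8(17),13(16),14-trien-3-one | C=C1CC[C@H]2[C@@](C)(C[C@H](O[Si](CC)(CC)CC)C(=O)[C@]2(C)CO[Si](C)(C)C(C)(C)C)[C@@H]1CCc1ccoc1 | intermediate
15 | (2S,3S,4S,5S,9R,10S)-18-(tert-butyldimethylsilyloxy)-2-(triethylsilyloxy)-15,16-epoxylabda-8(17),13(16),14-trien-3-ol (2,3-trans-diequatorial) | C=C1CC[C@H]2[C@@](C)(C[C@H](O[Si](CC)(CC)CC)[C@@H](O)[C@]2(C)CO[Si](C)(C)C(C)(C)C)[C@@H]1CCc1ccoc1 | intermediate
16 | angelic acid, (2Z)-2-methylbut-2-enoic acid | C/C=C(/C)C(=O)O | starting material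
17 | (2Z)-2-methylbut-2-enoic 2,4,6-trichlorobenzoic anhydride | C/C=C(/C)C(=O)OC(=O)c1c(Cl)cc(Cl)cc1Cl | intermediate (not isolated)
18 | (2S,3S,4S,5S,9R,10S)-18-(tert-butyldimethylsilyloxy)-2-(triethylsilyloxy)-15,16-epoxylabda-8(17),13(16),14-trien-3-yl (2Z)-2-methylbut-2-enoate | C=C1CC[C@H]2[C@@](C)(C[C@H](O[Si](CC)(CC)CC)[C@@H](OC(=O)/C(C)=C\C)[C@]2(C)CO[Si](C)(C)C(C)(C)C)[C@@H]1CCc1ccoc1 | intermediate
19 | endoperoxide of 18: the furan ring as a 5-substituted 2,3,7-trioxabicyclo[2.2.1]hept-5-ene (both bridgehead configurations) | C=C1CC[C@H]2[C@@](C)(C[C@H](O[Si](CC)(CC)CC)[C@@H](OC(=O)/C(C)=C\C)[C@]2(C)CO[Si](C)(C)C(C)(C)C)[C@@H]1CCC1=CC2OOC1O2 | intermediate (not isolated)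
20 | (2S,3S,4S,5S,9R,10S,13Z)-18-(tert-butyldimethylsilyloxy)-15,16-dioxo-2-(triethylsilyloxy)labda-8(17),13-dien-3-yl (2Z)-2-methylbut-2-enoate | C=C1CC[C@H]2[C@@](C)(C[C@H](O[Si](CC)(CC)CC)[C@@H](OC(=O)/C(C)=C\C)[C@]2(C)CO[Si](C)(C)C(C)(C)C)[C@@H]1CC/C(=C/C=O)C=O | intermediate (not isolated)
21 | (2S,3S,4S,5S,9R,10S,13Z)-18-(tert-butyldimethylsilyloxy)-15,16-dihydroxy-2-(triethylsilyloxy)labda-8(17),13-dien-3-yl (2Z)-2-methylbut-2-enoate | C=C1CC[C@H]2[C@@](C)(C[C@H](O[Si](CC)(CC)CC)[C@@H](OC(=O)/C(C)=C\C)[C@]2(C)CO[Si](C)(C)C(C)(C)C)[C@@H]1CC/C(=C/CO)CO | intermediate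
22 | (2S,3S,4S,5S,9R,10S,13Z)-2,15,16,18-tetrahydroxylabda-8(17),13-dien-3-yl (2Z)-2-methylbut-2-enoate, CNP0324138.1 | C=C1CC[C@H]2[C@@](C)(C[C@H](O)[C@@H](OC(=O)/C(C)=C\C)[C@]2(C)CO)[C@@H]1CC/C(=C/CO)CO | target

Total steps: 13. Longest linear sequence: 13 steps (1 to 22).

**Steps most likely to fail**

Step 6 (key step). What may go wrong: the last radical is not funnelled cleanly to the exocyclic alkene (endocyclic isomers, premature reduction, or a third ring closure onto the furan), or the planar C4 radical shows weak facial preference. The fallback replaces the radical cascade by a cationic, stereospecific epoxide/allylsilane bicyclization, in which anti opening of the epoxide fixes C4 and loss of silicon can only give the 8(17)-alkene. It sets out from 2 (through its Grignard reagent 4) and returns at 10. Commercial geranyl acetate F1 is oxidised at the terminal E-methyl group (SeO2 cat., t-BuOOH) to the hydroxy acetate F2, and Sharpless epoxidation (Ti(OiPr)4, D-(−)-diethyl tartrate, t-BuOOH) gives the epoxy alcohol F3. Silylation (TBSCl, imidazole) gives the silyl ether F4, methanolysis (K2CO3, MeOH) the allylic alcohol F5, and MsCl/Et3N then LiBr the bromide F6. Alkylation of the dianion of methyl acetoacetate (NaH, then n-BuLi) with F6 gives the β-keto ester F7. Its (Z)-enol triflate F8 (NaH, PhNTf2) is coupled with Me3SiCH2MgCl under Pd(PPh3)4 (zerovalent palladium) to give, with retention, the allylsilane ester F9. DIBAL-H gives the allylic alcohol F10, MsCl/Et3N then LiBr the bromide F11, and Li2CuCl4-catalysed coupling with Grignard reagent 4 the epoxy allylsilane F12. MeAlCl2 in CH2Cl2 at −78 °C should then cyclise F12 through a chair–chair transition state directly to 10.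

Step 12. What may go wrong: loss of chemoselectivity or of Z geometry during the furan unmasking (cis–trans isomerisation or over-oxidation of the enedial, conjugate reduction). The fallback unmasks the furan before the ester is present, through the lactone oxidation level and a strong hydride. It sets out from 15 and returns at 22. Photooxygenation of 15 in the presence of a hindered amine (O2, light, sensitiser, i-Pr2NEt, CH2Cl2, −78 °C) gives the γ-hydroxybutenolide F13, NaBH4 reduces it to the butenolide F14, and DIBAL-H reduces the lactone to the (13Z)-15,16-diol F15. Selective silylation of the two primary allylic hydroxyls (TBSCl, imidazole, 0 °C) gives the bis-silyl ether F16, Yamaguchi esterification with 16 as in step 11 gives the angelate F17, and HF·pyridine removes all four silyl groups to give 22.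

Step 11. What may go wrong: sluggish acylation of the hindered C3 hydroxyl, accompanied by isomerisation of the angeloyl unit to the tigloyl unit (Z to E) under forcing conditions. The fallback builds the Z-alkene on the substrate after acylation. It sets out from 15 and returns at 18. Esterification of 15 with 2-[bis(2,2,2-trifluoroethoxy)phosphoryl]propanoic acid (DCC, DMAP, CH2Cl2) gives the phosphonate ester F18. Still–Gennari olefination (KHMDS, 18-crown-6, THF, −78 °C; acetaldehyde) should then give the (Z)-2-methylbut-2-enoate 18 under kinetic control.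

**Further compounds**

F1 | step 6 | geranyl acetate, (2E)-3,7-dimethylocta-2,6-dien-1-yl acetate | CC(=O)OC/C=C(\C)CCC=C(C)C
F2 | step 6 | (2E,6E)-8-hydroxy-3,7-dimethylocta-2,6-dien-1-yl acetate | CC(=O)OC/C=C(\C)CC/C=C(\C)CO
F3 | step 6 | (2E)-5-[(2R,3R)-3-(hydroxymethyl)-3-methyloxiran-2-yl]-3-methylpent-2-en-1-yl acetate | CC(=O)OC/C=C(\C)CC[C@H]1O[C@]1(C)CO
F4 | step 6 | (2E)-5-[(2R,3R)-3-[(tert-butyldimethylsilyloxy)methyl]-3-methyloxiran-2-yl]-3-methylpent-2-en-1-yl acetate | CC(=O)OC/C=C(\C)CC[C@H]1O[C@]1(C)CO[Si](C)(C)C(C)(C)C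
F5 | step 6 | (2E)-5-[(2R,3R)-3-[(tert-butyldimethylsilyloxy)methyl]-3-methyloxiran-2-yl]-3-methylpent-2-en-1-ol | OC/C=C(\C)CC[C@H]1O[C@]1(C)CO[Si](C)(C)C(C)(C)C
F6 | step 6 | (2E)-1-bromo-5-[(2R,3R)-3-[(tert-butyldimethylsilyloxy)methyl]-3-methyloxiran-2-yl]-3-methylpent-2-ene | BrC/C=C(\C)CC[C@H]1O[C@]1(C)CO[Si](C)(C)C(C)(C)C
F7 | step 6 | methyl (6E)-9-[(2R,3R)-3-[(tert-butyldimethylsilyloxy)methyl]-3-methyloxiran-2-yl]-7-methyl-3-oxonon-6-enoate | COC(=O)CC(=O)CC/C=C(\C)CC[C@H]1O[C@]1(C)CO[Si](C)(C)C(C)(C)C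
F8 | step 6 | methyl (2Z,6E)-9-[(2R,3R)-3-[(tert-butyldimethylsilyloxy)methyl]-3-methyloxiran-2-yl]-7-methyl-3-(trifluoromethylsulfonyloxy)nona-2,6-dienoate | COC(=O)/C=C(/CC/C=C(\C)CC[C@H]1O[C@]1(C)CO[Si](C)(C)C(C)(C)C)OS(=O)(=O)C(F)(F)F
F9 | step 6 | methyl (2Z,6E)-9-[(2R,3R)-3-[(tert-butyldimethylsilyloxy)methyl]-3-methyloxiran-2-yl]-7-methyl-3-[(trimethylsilyl)methyl]nona-2,6-dienoate | COC(=O)/C=C(/CC/C=C(\C)CC[C@H]1O[C@]1(C)CO[Si](C)(C)C(C)(C)C)C[Si](C)(C)C
F10 | step 6 | (2Z,6E)-9-[(2R,3R)-3-[(tert-butyldimethylsilyloxy)methyl]-3-methyloxiran-2-yl]-7-methyl-3-[(trimethylsilyl)methyl]nona-2,6-dien-1-ol | OC/C=C(/CC/C=C(\C)CC[C@H]1O[C@]1(C)CO[Si](C)(C)C(C)(C)C)C[Si](C)(C)C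
F11 | step 6 | (2Z,6E)-1-bromo-9-[(2R,3R)-3-[(tert-butyldimethylsilyloxy)methyl]-3-methyloxiran-2-yl]-7-methyl-3-[(trimethylsilyl)methyl]nona-2,6-diene | BrC/C=C(/CC/C=C(\C)CC[C@H]1O[C@]1(C)CO[Si](C)(C)C(C)(C)C)C[Si](C)(C)C
F12 | step 6 | tert-butyl{[(2R,3R)-3-[(3E,7Z)-10-(furan-3-yl)-3-methyl-7-[(trimethylsilyl)methyl]deca-3,7-dien-1-yl]-2-methyloxiran-2-yl]methoxy}dimethylsilane | o1ccc(c1)CC/C=C(/CC/C=C(\C)CC[C@H]1O[C@]1(C)CO[Si](C)(C)C(C)(C)C)C[Si](C)(C)C
F13 | step 12 | γ-hydroxybutenolide from 15: side chain at C12 is 5-hydroxy-2-oxo-2,5-dihydrofuran-4-yl (both hemiacetal epimers), 3-OH free | C=C1CC[C@H]2[C@@](C)(C[C@H](O[Si](CC)(CC)CC)[C@@H](O)[C@]2(C)CO[Si](C)(C)C(C)(C)C)[C@@H]1CCC1=CC(=O)OC1O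
F14 | step 12 | butenolide: side chain at C12 is 2-oxo-2,5-dihydrofuran-4-yl (labd-13-en-15,16-olide type), 3-OH free | C=C1CC[C@H]2[C@@](C)(C[C@H](O[Si](CC)(CC)CC)[C@@H](O)[C@]2(C)CO[Si](C)(C)C(C)(C)C)[C@@H]1CCC1=CC(=O)OC1
F15 | step 12 | (2S,3S,4S,5S,9R,10S,13Z)-18-(tert-butyldimethylsilyloxy)-2-(triethylsilyloxy)labda-8(17),13-diene-3,15,16-triol | C=C1CC[C@H]2[C@@](C)(C[C@H](O[Si](CC)(CC)CC)[C@@H](O)[C@]2(C)CO[Si](C)(C)C(C)(C)C)[C@@H]1CC/C(=C/CO)CO
F16 | step 12 | (2S,3S,4S,5S,9R,10S,13Z)-15,16,18-tris(tert-butyldimethylsilyloxy)-2-(triethylsilyloxy)labda-8(17),13-dien-3-ol | C=C1CC[C@H]2[C@@](C)(C[C@H](O[Si](CC)(CC)CC)[C@@H](O)[C@]2(C)CO[Si](C)(C)C(C)(C)C)[C@@H]1CC/C(=C/CO[Si](C)(C)C(C)(C)C)CO[Si](C)(C)C(C)(C)C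
F17 | step 12 | (2S,3S,4S,5S,9R,10S,13Z)-15,16,18-tris(tert-butyldimethylsilyloxy)-2-(triethylsilyloxy)labda-8(17),13-dien-3-yl (2Z)-2-methylbut-2-enoate | C=C1CC[C@H]2[C@@](C)(C[C@H](O[Si](CC)(CC)CC)[C@@H](OC(=O)/C(C)=C\C)[C@]2(C)CO[Si](C)(C)C(C)(C)C)[C@@H]1CC/C(=C/CO[Si](C)(C)C(C)(C)C)CO[Si](C)(C)C(C)(C)C
F18 | step 11 | 3-O-{2-[bis(2,2,2-trifluoroethoxy)phosphoryl]propanoyl} ester of 15 (both epimers at the phosphonate carbon) | C=C1CC[C@H]2[C@@](C)(C[C@H](O[Si](CC)(CC)CC)[C@@H](OC(=O)C(C)P(=O)(OCC(F)(F)F)OCC(F)(F)F)[C@]2(C)CO[Si](C)(C)C(C)(C)C)[C@@H]1CCc1ccoc1
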